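## The problem

Target 13 is a cyclohexene with an oxygen on each of its four sp3 ring carbons and a benzoyloxymethyl branch on the alkene. The ring is numbered C1 (OMe), C2=C3 (C3 bears C7H2OBz), C4 (OH), C5 (OBz), C6 (OH); with the ring drawn flat and numbered clockwise, β means towards the viewer. The four contiguous stereocentres are then 1β-OMe, 4β-OH, 5β-OBz and 6α-OH, (1S,4R,5R,6R): O4/O5 cis, O5/O6 trans, O6/O1 trans. Five oxygens must be told apart: a methyl ether, a primary and a secondary benzoate, and two free secondary hydroxyls that flank the secondary benzoate. This arrangement is fragile: the O5 benzoate can migrate to O4 or O6 under base, the allylic C–O bonds at C1, C4 and C7 ionise in strong acid, and any intermediate with a carbonyl at C4 can eliminate the C6 and C1 oxygens and aromatise. Three control elements are available: a cis-fused ketal on O4/O5 shields the β face and sends an oxidant to the α face of C1/C6, C1 can be set by inversion at an oxirane, and an α-hydroxyl on C6 can deliver hydride to the α face of C4. The feature that makes the key step possible is that O4/O5 (cis), O6 (anti to them) and O1 (trans to O6) form exactly the pattern left when one alkene of meso cis-cyclohexa-3,5-diene-1,2-diol is epoxidised anti to the diol and opened at its allylic carbon; because that diene is meso, choosing one of its two enantiotopic alkenes fixes the absolute configuration of all four centres in one catalytic step. What the diene does not supply is the one-carbon branch C7 on vinylic C3, which must be added later without losing control of C4.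

## Retrosynthesis

**C4–H (13 ⇒ 12).** The last bond formed is C4–H, by reduction of β-hydroxy enone 12. C4 cannot keep its original configuration, because attaching C7 to C3 is easiest when C4 is a carbonyl. An undirected small hydride would be expected to attack axially and give the 4α (trans) alcohol. Hydride delivered from a boron bound to the 6α-hydroxyl can only arrive on the α face, which gives the 4,6-anti diol and hence the 4β-OH cis to O5. Putting this step last also means the migration-prone cis-hydroxy benzoate is never exposed to a deprotection. What is asked of the forward reaction is strictly intramolecular hydride transfer.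

**O6–PMB and the two benzoyl C–O bonds (12 ⇒ 11 ⇒ 10).** Compound 12 comes from its 4-methoxybenzyl (PMB) ether 11, and 11 from diol 10 by cutting both ester bonds. In 10, C4 is a ketone and O6 is an ether, so O5 and O7 are the only free hydroxyls. Exhaustive benzoylation therefore needs no regioselectivity, in contrast to selective acylation of a tetraol at the end. PMB is chosen because it is removed by neutral oxidation.

**C3–C7 (10 ⇒ 8 + 9).** The hydroxymethyl group is cut from the α-carbon of enone 8 and traced to formaldehyde 9 (Morita–Baylis–Hillman). This is one step against two for α-halogenation and cross-coupling, and the carbon arrives at the right oxidation level. The forward reaction must run under base mild enough that 8 does not eliminate O6.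

**C4 oxidation level and the O4/O5/O6 labels (8 ⇒ 7 ⇒ 6 ⇒ 5).** Enone 8 comes from cis-diol 7 by oxidation of the allylic hydroxyl only; this is the operation that distinguishes O4 from O5. Diol 7 comes from acetonide 6, and 6 from alcohol 5 by etherification of O6 while O4 and O5 are still tied in the ketal. Each oxygen is labelled by the step that reveals it, so no selective protection is needed.

**C1–OMe (5 ⇒ 3 + 4).** Cutting the C1–O(Me) bond leads to vinyl oxirane 3 and methanol 4. Opening at the allylic carbon with inversion gives the trans methoxy alcohol directly; methylating a diol would require choosing between two hydroxyls. The forward reaction must attack C1 and neither C6 nor, in a conjugate sense, C3.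

**C1–O and C6–O, the oxirane (3 ⇒ 2).** Removing the oxirane oxygen gives meso diene acetonide 2, an achiral compound with a mirror plane. This is the largest simplification of the route: four stereocentres are traded for a choice between two enantiotopic alkenes. The forward reaction needs a chiral oxygen-transfer catalyst for that choice and the ketal for the α face.

**Ketal C–O bonds (2 ⇒ 1).** Acetonide 2 comes from commercial cis-cyclohexa-3,5-diene-1,2-diol 1 by ketalisation.

## Roads not taken

Alternative 1: The ring is cut at C3–C4 and built from the chiral pool. D-Xylose A1 would be converted (2-O-methylation, 3,4-di-O-PMB protection, Wittig olefination at the anomeric carbon with a thioester ylide, oxidation of the primary alcohol) into open-chain enethioate aldehyde A2; xylose C2, C3 and C4 become C1, C6 and C5 of the target. A nucleophilic phosphine or amine catalyst then adds to C2, the enolate attacks the aldehyde and the catalyst leaves: an intramolecular Morita–Baylis–Hillman closure to cyclohexenol thioester A3, with C7 already on C3.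
- Merits: three of the four centres come enantiopure from a sugar, with no dependence on a catalyst's selectivity; C4 is formed once and never oxidised again; ring closure and C7 installation coincide.
- Weak points: the three secondary hydroxyls of xylose must each receive a different group before the chain is opened, which costs steps. In A3, O5 and O6 carry the same PMB group, so the end of the route still faces selective benzoylation of O5 beside free O4 and O6. The C4 configuration depends on substrate-controlled diastereoselection in the ring closure, which is not assured. A2 is a β-alkoxy aldehyde prone to elimination.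
- Comparison: this road is better in absolute stereocontrol and avoids the oxidation–reduction at C4. The chosen plan offers a shorter sequence (10 steps), four centres from one catalytic step, and a built-in distinction of O4, O5 and O6.

Alternative 2: Here nothing in the ring is cut; the C4–O and C5–O bonds are made on an arene. Toluene dioxygenase in whole cells adds O2 across two adjacent carbons of bromobenzene A4 to give (1S,2S)-3-bromocyclohexa-3,5-diene-1,2-diol A5, whose bromine sits on the future C3 and whose two carbinols have the configuration of C4 and C5. Ketalisation, peracid epoxidation of the distal alkene anti to the ketal, and methanolysis at the allylic carbon would follow as in the chosen route; the vinyl bromide would then be converted to CH2OH by a Stille hydroxymethylation or a carbonylation.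
- Merits: A5 is essentially a single enantiomer. The bromine directs the peracid to the other alkene and serves as the handle for C7, so C4 never leaves the alcohol oxidation state and no enone or stereoselective reduction is needed. In stereochemical security, and probably in step count, this road is stronger than the chosen one.
- Weak points: O4 and O5 leave the same ketal together, so placing a benzoate on O5 only, beside free O4 and O6, needs regioselective acylation of a cis-diol or further protecting groups. The C7 installation needs organotin or carbon monoxide chemistry. The enzyme gives one enantiomeric series only.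
- Comparison: the chosen plan answers with the automatic O4/O5 distinction (C4 is a ketone while O5 and O7 are acylated), access to either enantiomer by catalyst choice, and C7 from formaldehyde. It accepts in return an enantioselectivity risk and a second setting of C4.

Alternative 3: The ring is cut at C3–C4 and C5–C6. Furfuryl acetate A6 and vinylene carbonate A7 would combine in an endo Diels–Alder reaction to give 7-oxanorbornene carbonate A8, which holds all seven carbons, the cis C4/C5 oxygens and, through the bridge, O6 anti to them. Acid-promoted SN2′ opening of the bridge with methanol 4 at C1 would move the alkene to C2=C3 and leave O6 as the free hydroxyl.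
- Merits: this is the most convergent plan, from two cheap achiral materials, with C7 in place and C4 never oxidised.
- Weak points: furan cycloadditions with this dienophile are slow and reversible, and the exo adduct, which has the wrong C5/C6 relationship, is the thermodynamic one. A8 is formed racemic and needs a resolution. The bridge opening must choose between two allylic termini and proceed anti. O4 and O5 again emerge together from the carbonate.
- Comparison: this road is shorter on paper but has no absolute control and two uncertain selectivities. The chosen plan has one catalytic asymmetric step whose facial course is fixed by the substrate.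

Key step: step 2

Assumption: the sense of induction in step 2 is assigned by analogy with indene, the second alkene of 2 standing in for the arene; on that model the (R,R) catalyst leads to 3, and the route is written with it.

## Route

Step 1
Reactants: 1 cis-cyclohexa-3,5-diene-1,2-diol
Product: 2 meso cis-2,2-dimethyl-3a,7a-dihydro-1,3-benzodioxole (the 4β,5β-O-isopropylidene diene)
Conditions: 2,2-dimethoxypropane, p-TsOH·H2O (1 mol %), acetone, 0 °C, 30 min; Et3N quench; used promptly
Reagents that add atoms: 2,2-dimethoxypropane, COC(C)(C)OC
Why: Acid-catalysed transketalisation; the cis-diol closes the five-membered dioxolane readily, and cold, brief, catalytic acid with a basic quench should avoid dehydration of 1 to phenol. No stereocentre changes and 2 stays meso.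

Step 2
Reactants: 2 meso cis-2,2-dimethyl-3a,7a-dihydro-1,3-benzodioxole
Product: 3 1α,6α-epoxy-4β,5β-(isopropylidenedioxy)cyclohex-2-ene (oxirane anti to the dioxolane)
Conditions: (R,R)-(salen)MnCl (4 mol %, trivalent manganese; salen = N,N'-bis(3,5-di-tert-butylsalicylidene)cyclohexane-1,2-diamine dianion), 4-phenylpyridine N-oxide (20 mol %), aq. NaOCl buffered to pH 11.3 with Na2HPO4, CH2Cl2, 0 °C
Reagents that add atoms: sodium hypochlorite, [Na+].[O-]Cl
Why: Jacobsen–Katsuki epoxidation: NaOCl oxidises the trivalent manganese complex to an oxo-manganese species (pentavalent manganese), which transfers oxygen to one cis alkene of the conjugated diene through a short-lived allylic radical that collapses to the oxirane. The closest known reaction type is the asymmetric epoxidation of cyclic conjugated cis-dienes and of indene with this catalyst; on a meso diene, face selection becomes selection between two enantiotopic alkenes. The one ring formed, the oxirane, closes by oxygen-atom transfer across C1=C6 (a formal [2+1] addition), and inside the six-membered ring the radical can only collapse to the cis-fused oxirane. C1 and C6 are the new stereocentres: their α configuration is set by the cis-fused dioxolane, which covers the β face of both alkenes, while the salen ligand decides which alkene reacts and so fixes the absolute sense of C4 and C5 as well. Three selectivities are needed: enantiotopic-group selection (side-on approach over the diimine bridge, the second alkene playing the part of the aryl group of indene), anti-facial attack (the acetonide), and mono-epoxidation (the conjugated alkene of 2 is more reactive towards the electrophilic oxo species than the isolated alkene left in 3). The buffered basic medium protects both the acid-labile diene and the vinyl oxirane.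

Step 3
Reactants: 3 1α,6α-epoxy-4β,5β-(isopropylidenedioxy)cyclohex-2-ene; 4 methanol
Product: 5 1β-methoxy-4β,5β-(isopropylidenedioxy)cyclohex-2-en-6α-ol
Conditions: MeOH, camphor-10-sulfonic acid (5 mol %), 0 °C; Et3N quench
Reagents that add atoms: none
Why: Acid-catalysed SN2 opening of a vinyl oxirane: methanol attacks the protonated epoxide at allylic C1, whose C–O bond is weakened by the adjacent π system, while C6 is deactivated by the neighbouring C5–O bond and shielded by the dioxolane. Inversion at C1 gives 1β-OMe trans to the retained 6α-OH.

Step 4
Reactants: 5 1β-methoxy-4β,5β-(isopropylidenedioxy)cyclohex-2-en-6α-ol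
Product: 6 1β-methoxy-6α-(4-methoxybenzyloxy)-4β,5β-(isopropylidenedioxy)cyclohex-2-ene
Conditions: NaH, 4-methoxybenzyl chloride, Bu4NI (cat.), DMF, 0 °C to rt
Reagents that add atoms: 4-methoxybenzyl chloride, COc1ccc(CCl)cc1
Why: Williamson etherification on a substrate with no base-sensitive group. PMB should survive aqueous acid, MnO2, amine/bicarbonate and acylation, and it is later removed by neutral oxidation.

Step 5
Reactants: 6 1β-methoxy-6α-(4-methoxybenzyloxy)-4β,5β-(isopropylidenedioxy)cyclohex-2-ene
Product: 7 1β-methoxy-6α-(4-methoxybenzyloxy)cyclohex-2-ene-4β,5β-diol
Conditions: AcOH/H2O 4:1, 45 °C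
Reagents that add atoms: none
Why: Acid hydrolysis of the isopropylidene ketal; the PMB and methyl ethers are stable to aqueous acetic acid, and no stereocentre is touched.

Step 6
Reactants: 7 1β-methoxy-6α-(4-methoxybenzyloxy)cyclohex-2-ene-4β,5β-diol
Product: 8 5β-hydroxy-1β-methoxy-6α-(4-methoxybenzyloxy)cyclohex-2-en-4-one
Conditions: activated MnO2 (excess), CH2Cl2, rt
Reagents that add atoms: none
Why: MnO2 oxidises allylic alcohols chemoselectively; only C4–OH is allylic, so O5 stays a free hydroxyl and is thereby distinguished from O4. The C4 centre is deliberately given up here and restored in step 10.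

Step 7
Reactants: 8 5β-hydroxy-1β-methoxy-6α-(4-methoxybenzyloxy)cyclohex-2-en-4-one; 9 formaldehyde
Product: 10 5β-hydroxy-3-(hydroxymethyl)-1β-methoxy-6α-(4-methoxybenzyloxy)cyclohex-2-en-4-one
Conditions: 37% aq. HCHO, imidazole (1 equiv), THF/1 M aq. NaHCO3, rt
Reagents that add atoms: none
Why: Morita–Baylis–Hillman hydroxymethylation of a cyclic enone: imidazole adds to C2, the enolate attacks formaldehyde through C3, and loss of imidazole restores the enone with the new C3–C7 bond. No stereocentre is formed, and the weakly basic medium should keep enolisation towards C5 slow.

Step 8
Reactants: 10 5β-hydroxy-3-(hydroxymethyl)-1β-methoxy-6α-(4-methoxybenzyloxy)cyclohex-2-en-4-one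
Product: 11 5β-benzoyloxy-3-(benzoyloxymethyl)-1β-methoxy-6α-(4-methoxybenzyloxy)cyclohex-2-en-4-one
Conditions: BzCl (2.5 equiv), pyridine, CH2Cl2, 0 °C
Reagents that add atoms: benzoyl chloride, O=C(Cl)c1ccccc1
Why: Exhaustive acylation of the only two free hydroxyls, primary O7 and O5; O4 is a ketone and O6 an ether, so no regioselectivity is required. Pyridine without a stronger base should avoid elimination of the O6 ether.

Step 9
Reactants: 11 5β-benzoyloxy-3-(benzoyloxymethyl)-1β-methoxy-6α-(4-methoxybenzyloxy)cyclohex-2-en-4-one
Product: 12 5β-benzoyloxy-3-(benzoyloxymethyl)-6α-hydroxy-1β-methoxycyclohex-2-en-4-one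
Conditions: DDQ, CH2Cl2/pH 7 phosphate buffer 10:1, 0 °C to rt; product used directly
Reagents that add atoms: none
Why: Oxidative cleavage of the PMB ether by DDQ through the benzylic oxocarbenium ion, which water hydrolyses. The neutral buffered medium should leave the benzoates, the enone and the β-hydroxy ketone intact.

Step 10
Reactants: 12 5β-benzoyloxy-3-(benzoyloxymethyl)-6α-hydroxy-1β-methoxycyclohex-2-en-4-one
Product: 13 [(3S,4R,5R,6R)-5-(benzoyloxy)-4,6-dihydroxy-3-methoxycyclohex-1-en-1-yl]methyl benzoate (route numbering: 1β-OMe, 4β-OH, 5β-OBz, 6α-OH)
Conditions: Me4NBH(OAc)3 (5 equiv), MeCN/AcOH 1:1, −30 to −20 °C; aq. potassium sodium tartrate work-up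
Reagents that add atoms: none
Why: Evans–Saksena hydroxyl-directed reduction: the 6α-hydroxyl exchanges an acetate on boron and the bound hydride is delivered through a six-membered chair-like transition state to the α face of C4, giving 4β-OH anti to O6 and therefore cis to the O5 benzoate. The free reagent is too weak to reduce the ketone intermolecularly, so the face is fixed by the tether, and the acidic medium suppresses benzoate migration.

## Compound list

1 | cis-cyclohexa-3,5-diene-1,2-diol (meso) | O[C@@H]1C=CC=C[C@@H]1O | starting material
2 | meso cis-2,2-dimethyl-3a,7a-dihydro-1,3-benzodioxole | C1=C[C@H]2OC(C)(C)O[C@H]2C=C1 | intermediate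
3 | 1α,6α-epoxy-4β,5β-(isopropylidenedioxy)cyclohex-2-ene | C1=C[C@H]2OC(C)(C)O[C@H]2[C@@H]3O[C@H]13 | intermediate
4 | methanol | CO | starting material
5 | 1β-methoxy-4β,5β-(isopropylidenedioxy)cyclohex-2-en-6α-ol | CO[C@H]1C=C[C@H]2OC(C)(C)O[C@H]2[C@@H]1O | intermediate
6 | 1β-methoxy-6α-(4-methoxybenzyloxy)-4β,5β-(isopropylidenedioxy)cyclohex-2-ene | CO[C@H]1C=C[C@H]2OC(C)(C)O[C@H]2[C@@H]1OCc1ccc(OC)cc1 | intermediate
7 | 1β-methoxy-6α-(4-methoxybenzyloxy)cyclohex-2-ene-4β,5β-diol | CO[C@H]1C=C[C@@H](O)[C@@H](O)[C@@H]1OCc1ccc(OC)cc1 | intermediate
8 | 5β-hydroxy-1β-methoxy-6α-(4-methoxybenzyloxy)cyclohex-2-en-4-one | CO[C@H]1C=CC(=O)[C@@H](O)[C@@H]1OCc1ccc(OC)cc1 | intermediate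
9 | formaldehyde | C=O | starting material
10 | 5β-hydroxy-3-(hydroxymethyl)-1β-methoxy-6α-(4-methoxybenzyloxy)cyclohex-2-en-4-one | CO[C@H]1C=C(CO)C(=O)[C@@H](O)[C@@H]1OCc1ccc(OC)cc1 | intermediate
11 | 5β-benzoyloxy-3-(benzoyloxymethyl)-1β-methoxy-6α-(4-methoxybenzyloxy)cyclohex-2-en-4-one | CO[C@H]1C=C(COC(=O)c2ccccc2)C(=O)[C@@H](OC(=O)c2ccccc2)[C@@H]1OCc1ccc(OC)cc1 | intermediate
12 | 5β-benzoyloxy-3-(benzoyloxymethyl)-6α-hydroxy-1β-methoxycyclohex-2-en-4-one | CO[C@H]1C=C(COC(=O)c2ccccc2)C(=O)[C@@H](OC(=O)c2ccccc2)[C@@H]1O | intermediate
13 | [(3S,4R,5R,6R)-5-(benzoyloxy)-4,6-dihydroxy-3-methoxycyclohex-1-en-1-yl]methyl benzoate | CO[C@H]1C=C(COC(=O)c2ccccc2)[C@@H](O)[C@@H](OC(=O)c2ccccc2)[C@@H]1O | target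

## Step count and risks

Total step count: 10. Longest linear sequence: 10 steps (1 to 13); the route is fully linear, with 4 and 9 entering as one-carbon reactants.

**Step 2 (key step).** The catalyst may discriminate poorly between the two enantiotopic alkenes, or in the opposite sense, because the diene offers a vinyl group where the catalyst is usually given an arene. Over-oxidation of the remaining alkene and acid-induced decomposition or dimerisation of the diene are further hazards. Fallback, setting out from 2: epoxidation with mCPBA (CH2Cl2, NaHCO3) under the same acetonide control should give the racemic anti-epoxide F1, and methanolysis as in step 3 the racemic methoxy alcohol F2. Esterification with (S)-O-methylmandelic acid (DCC, DMAP) then gives two diastereomers, the (S)-O-methylmandelate of 5 F3 and the (S)-O-methylmandelate of the enantiomer of 5 F4, to be separated by chromatography or crystallisation. K2CO3 in methanol releases 5 from F3, where the route is rejoined. This replaces asymmetric catalysis by a classical resolution and costs half the material.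

**Step 10.** Intramolecular hydride delivery must pass through the ring conformer in which O6 is axial, which also puts O5 and O1 syn-diaxial. If this makes the directed pathway slow, undirected axial attack (giving the 4α alcohol trans to O5) or elimination from the β-hydroxy ketone could compete. Fallback, setting out from 11 so that 12 is never formed: Corey–Bakshi–Shibata reduction ((R)-2-methyl-CBS-oxazaborolidine, catecholborane, toluene, −78 °C) places the choice of face in the reagent. Taking the substituted alkenyl arm at C3 as the larger group, as in 2-substituted cyclohexenones, this catalyst enantiomer should deliver hydride to the α face and give the 4β-alcohol PMB ether F5. DDQ as in step 9 then gives 13.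

**Step 7.** The amine/bicarbonate medium may trigger enolisation towards C5 followed by loss of the O6 ether and aromatisation; the conjugate addition at C2 next to the methoxy-bearing carbon may also be slow. Fallback, setting out from 8: α-iodination (I2, pyridine, CH2Cl2) gives the 3-iodo enone F6 without aldehyde or aqueous base. Stille coupling with Bu3SnCH2OH (Pd(PPh3)4, zerovalent palladium, dioxane, 80 °C) then forms C3–C7 under neutral conditions and rejoins the route at 10.

**Step 3.** Allylic-cation character in the protonated oxirane may erode regiocontrol (conjugate opening at C3, or loss of inversion), and acid in methanol may exchange the ketal. Fallback, setting out from 3: direct SN2 opening of the unactivated oxirane by methoxide (NaOMe cat., MeOH, 50 °C) changes the mechanism from acid-activated to anionic, removes the cation pathway, leaves the ketal untouched, and returns to 5 with no new compound (F0).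

## Further compounds

F1 | step 2 | racemic 1,6-epoxy-4,5-(isopropylidenedioxy)cyclohex-2-ene (anti), equal mixture of 3 and its enantiomer | C1=C[C@H]2OC(C)(C)O[C@H]2[C@@H]3O[C@H]13.C1=C[C@@H]2OC(C)(C)O[C@@H]2[C@H]3O[C@@H]13
F2 | step 2 | racemic methoxy alcohol, equal mixture of 5 and its enantiomer | CO[C@H]1C=C[C@H]2OC(C)(C)O[C@H]2[C@@H]1O.CO[C@@H]1C=C[C@@H]2OC(C)(C)O[C@@H]2[C@H]1O
F3 | step 2 | (S)-O-methylmandelate (6-O-ester) of 5 | CO[C@H]1C=C[C@H]2OC(C)(C)O[C@H]2[C@@H]1OC(=O)[C@@H](OC)c1ccccc1
F4 | step 2 | (S)-O-methylmandelate of the enantiomer of 5 | CO[C@@H]1C=C[C@@H]2OC(C)(C)O[C@@H]2[C@H]1OC(=O)[C@@H](OC)c1ccccc1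
F5 | step 10 | 5β-benzoyloxy-3-(benzoyloxymethyl)-1β-methoxy-6α-(4-methoxybenzyloxy)cyclohex-2-en-4β-ol | CO[C@H]1C=C(COC(=O)c2ccccc2)[C@@H](O)[C@@H](OC(=O)c2ccccc2)[C@@H]1OCc1ccc(OC)cc1
F6 | step 7 | 5β-hydroxy-3-iodo-1β-methoxy-6α-(4-methoxybenzyloxy)cyclohex-2-en-4-one | CO[C@H]1C=C(I)C(=O)[C@@H](O)[C@@H]1OCc1ccc(OC)cc1
F0 | step 3 | none | none
A1 | alternative 1 | D-xylose (open-chain form) | O=C[C@H](O)[C@@H](O)[C@H](O)CO
A2 | alternative 1 | S-ethyl (E)-4-methoxy-5,6-bis(4-methoxybenzyloxy)-7-oxohept-2-enethioate (D-xylo configuration) | CCSC(=O)/C=C/[C@H](OC)[C@@H](OCc1ccc(OC)cc1)[C@H](OCc1ccc(OC)cc1)C=O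
A3 | alternative 1 | S-ethyl 4β-hydroxy-1β-methoxy-5β,6α-bis(4-methoxybenzyloxy)cyclohex-2-ene-3-carbothioate (target numbering) | CO[C@H]1C=C(C(=O)SCC)[C@@H](O)[C@@H](OCc2ccc(OC)cc2)[C@@H]1OCc1ccc(OC)cc1
A4 | alternative 2 | bromobenzene | Brc1ccccc1
A5 | alternative 2 | (1S,2S)-3-bromocyclohexa-3,5-diene-1,2-diol | O[C@@H]1C(Br)=CC=C[C@@H]1O
A6 | alternative 3 | furfuryl acetate | CC(=O)OCc1ccco1
A7 | alternative 3 | vinylene carbonate | O=C1OC=CO1
A8 | alternative 3 | endo 7-oxanorbornene cyclic carbonate with bridgehead acetoxymethyl | C1=C[C@@]2(COC(C)=O)[C@H]3OC(=O)O[C@H]3[C@@H]1O2
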